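**Plan**

- Cuts, in retrosynthetic order: the two tropolone O–CH3 bonds and the C10 O–Si bond; the two tertiary ether O–C6' bonds of the dihydropyrans; both CH2–C5' (sp3–sp2) bonds at once; both CH2–B bonds (from CH2–Br); the ring alkene C4=C5; the C9–C10 bond; and, in each half, one C–C bond made by opening a Sharpless epoxide (C8–C9, C1–CH2).
- Feature used: each seven-membered tropolone ring touches the eleven-membered carbocycle at only two atoms, an exocyclic CH2 carbon (on C1 and on C8, bonded to tropolone C5') and a tertiary ether oxygen (on C11 and on C7, bonded to C6'). The two CH2–C5' bonds are the same kind of bond, so one carbocycle with two primary CH2–B carbons can take up two molecules of a single 5-bromotropone.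
- Forward order: west epoxy aldehyde 6 and east iodide 16 are joined at C9–C10; metathesis closes the carbocycle (the only ring made before the coupling); two CH2Bpin arms are installed; two preformed tropone rings (ring expansion of a Birch diene) are coupled on; both dihydropyran rings then close and the tropolones are unmasked.
- Stereochemistry: C11 and C1 come from Sharpless epoxidation (L-(+)-tartrate) of a Z-allylic alcohol plus invertive epoxide opening; C7 and C8 from Sharpless epoxidation (D-(−)-tartrate) of an E-allylic alcohol plus invertive opening; C10 from a chelation-controlled Zn(BH4)2 reduction; the E-olefin from ring-closing metathesis.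

Key step: step 26

Remark (numbering): carbocycle atoms are C1 (CH carrying the CH2 arm on the gem-dimethyl side), C2, C3 (CMe2), C4=C5, C6, C7 (C–Me, O), C8 (CH carrying the second arm), C9, C10 (CH–O), C11 (C–Me, O); open-chain precursors use the same labels, descriptors such as (1R,7R,…) refer to them, and tropone atoms carry primes.

Remark (bromotropone): electrophilic bromination of a 2,6-dimethoxy-4-methyltropone is expected at C7' (the CH between the two oxygen-bearing carbons), so the C5' bromine is placed instead as the carbene carbon of a dibromocyclopropane ring expansion that starts from 2-methylanisole.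

**West fragment**

Step 1
Reactants: 1 methyl 3,3-dimethylpent-4-enoate
Product: 2 3,3-dimethylpent-4-enal
Conditions: i-Bu2AlH (1.05 equiv), CH2Cl2, −78 °C
Reagents that add atoms: none
Why: Partial ester reduction with i-Bu2AlH should stop at the aldehyde because the tetrahedral aluminium hemiacetal persists at −78 °C until work-up.

Step 2
Reactants: 2 3,3-dimethylpent-4-enal
Product: 3 methyl (2Z)-2,5,5-trimethylhepta-2,6-dienoate
Conditions: methyl 2-[bis(2,2,2-trifluoroethoxy)phosphoryl]propanoate, KN(SiMe3)2, 18-crown-6, THF, −78 °C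
Reagents that add atoms: methyl 2-[bis(2,2,2-trifluoroethoxy)phosphoryl]propanoate, COC(=O)C(C)P(=O)(OCC(F)(F)F)OCC(F)(F)F
Why: Still–Gennari olefination, in which the electron-poor phosphonate and the crown-ether-separated potassium ion make elimination faster than equilibration, should give the Z-trisubstituted enoate that places the C2 chain cis to the future C10.

Step 3
Reactants: 3 methyl (2Z)-2,5,5-trimethylhepta-2,6-dienoate
Product: 4 (2Z)-2,5,5-trimethylhepta-2,6-dien-1-ol
Conditions: i-Bu2AlH (2.2 equiv), CH2Cl2, −78 → 0 °C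
Reagents that add atoms: none
Why: 1,2-Reduction of the enoate by i-Bu2AlH should give the allylic alcohol without touching the olefin geometry.

Step 4
Reactants: 4 (2Z)-2,5,5-trimethylhepta-2,6-dien-1-ol
Product: 5 [(2S,3R)-3-(2,2-dimethylbut-3-en-1-yl)-2-methyloxiran-2-yl]methanol
Conditions: Ti(Oi-Pr)4 (20 mol %), L-(+)-diethyl tartrate (24 mol %), t-BuOOH, 4 Å molecular sieves, CH2Cl2, −20 °C
Reagents that add atoms: tert-butyl hydroperoxide, CC(C)(C)OO
Why: Sharpless asymmetric epoxidation is directed by the allylic hydroxyl, so the remote vinyl group is spared, and the L-(+)-tartrate complex should deliver oxygen to the face that gives the (2S,3R)-epoxide, fixing C11 and provisionally C1.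

Step 5
Reactants: 5 [(2S,3R)-3-(2,2-dimethylbut-3-en-1-yl)-2-methyloxiran-2-yl]methanol
Product: 6 (2R,3R)-3-(2,2-dimethylbut-3-en-1-yl)-2-methyloxirane-2-carbaldehyde
Conditions: Dess–Martin periodinane, NaHCO3, CH2Cl2, 0 → 23 °C
Reagents that add atoms: none
Why: Dess–Martin oxidation of the primary alcohol should give the epoxy aldehyde, which cannot epimerise because its α-carbon is quaternary.

**East fragment**

Step 6
Reactants: 7 pent-1-en-4-yne
Product: 10 (2E)-3-methylhexa-2,5-dien-1-ol, via alkenylalane 8 (not isolated), via lithium alanate 9 (not isolated)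
Conditions: Me3Al, Cp2ZrCl2 (20 mol %), CH2Cl2, 0 → 23 °C; n-BuLi, THF, −78 °C; (CH2O)n, −78 → 23 °C
Reagents that add atoms: trimethylaluminium, C[Al](C)C; paraformaldehyde (as formaldehyde), C=O
Why: Negishi zirconium-catalysed carboalumination adds methyl and aluminium syn across the terminal alkyne with methyl on the internal carbon, and the derived alanate is hydroxymethylated with retention, so the E-trisubstituted allylic alcohol should result while the terminal alkene stays inert.

Step 7
Reactants: 10 (2E)-3-methylhexa-2,5-dien-1-ol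
Product: 11 [(2R,3R)-3-methyl-3-(prop-2-en-1-yl)oxiran-2-yl]methanol
Conditions: Ti(Oi-Pr)4 (10 mol %), D-(−)-diethyl tartrate (12 mol %), t-BuOOH, 4 Å molecular sieves, CH2Cl2, −20 °C
Reagents that add atoms: tert-butyl hydroperoxide, CC(C)(C)OO
Why: Sharpless asymmetric epoxidation of this geraniol-type alcohol with D-(−)-tartrate should give the (2R,3R)-epoxide, fixing C7 and provisionally C8, with the allyl group untouched.

Step 8
Reactants: 11 [(2R,3R)-3-methyl-3-(prop-2-en-1-yl)oxiran-2-yl]methanol
Product: 12 tert-butyl(dimethyl){[(2R,3R)-3-methyl-3-(prop-2-en-1-yl)oxiran-2-yl]methoxy}silane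
Conditions: TBSCl, imidazole, CH2Cl2, 0 → 23 °C
Reagents that add atoms: tert-butyl(chloro)dimethylsilane, CC(C)(C)[Si](C)(C)Cl
Why: Silylation of the primary alcohol keeps this CH2O arm distinct from the CH2OH arm made in step 9, so C8 stays stereogenic.

Step 9
Reactants: 12 tert-butyl(dimethyl){[(2R,3R)-3-methyl-3-(prop-2-en-1-yl)oxiran-2-yl]methoxy}silane
Product: 14 (2S,3R)-2-({[tert-butyl(dimethyl)silyl]oxy}methyl)-3-methylhex-5-ene-1,3-diol, via isopropoxysilane 13 (not isolated)
Conditions: (i-PrO)Me2SiCH2MgCl (3 equiv), CuI (10 mol %), THF, −30 → 0 °C; then KF, KHCO3, 30% H2O2, THF/MeOH, 23 °C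
Reagents that add atoms: (isopropoxydimethylsilyl)methylmagnesium chloride, CC(C)O[Si](C)(C)C[Mg]Cl; hydrogen peroxide, OO
Why: Copper-catalysed Grignard opening should go by SN2 attack at the less substituted epoxide carbon (C8) with inversion, which sets C8 while C7 keeps its oxygen, and Tamao–Kumada oxidation of the C–Si bond with retention turns the silylmethyl group into the CH2OH that becomes C9.

Step 10
Reactants: 14 (2S,3R)-2-({[tert-butyl(dimethyl)silyl]oxy}methyl)-3-methylhex-5-ene-1,3-diol
Product: 15 (4R,5S)-5-({[tert-butyl(dimethyl)silyl]oxy}methyl)-6-iodo-4-methylhex-1-en-4-ol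
Conditions: I2, PPh3, imidazole, CH2Cl2, 0 °C
Reagents that add atoms: iodine, II
Why: Appel-type iodination converts only the primary alcohol, since the tertiary alkoxyphosphonium cannot be displaced.

Step 11
Reactants: 15 (4R,5S)-5-({[tert-butyl(dimethyl)silyl]oxy}methyl)-6-iodo-4-methylhex-1-en-4-ol
Product: 16 tert-butyl{[(2S,3R)-2-(iodomethyl)-3-methyl-3-[(triethylsilyl)oxy]hex-5-en-1-yl]oxy}dimethylsilane
Conditions: Et3SiOTf, 2,6-lutidine, CH2Cl2, −78 → 0 °C
Reagents that add atoms: triethylsilyl trifluoromethanesulfonate, CC[Si](CC)(CC)OS(=O)(=O)C(F)(F)F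
Why: Silyl triflate silylation caps the tertiary alcohol, which removes the acidic proton before lithiation and prevents hemiketal formation with the C10 ketone of step 13.

**Union, carbocycle and boronate**

Step 12
Reactants: 16 tert-butyl{[(2S,3R)-2-(iodomethyl)-3-methyl-3-[(triethylsilyl)oxy]hex-5-en-1-yl]oxy}dimethylsilane; 6 (2R,3R)-3-(2,2-dimethylbut-3-en-1-yl)-2-methyloxirane-2-carbaldehyde
Product: 18 (1R,7R,8S,11S)-1,11-epoxy alcohol with 10-OH (both C10 epimers), 7-OTES and 8-CH2OTBS, via alkyllithium 17 (not isolated)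
Conditions: t-BuLi (2.1 equiv), Et2O/pentane, −78 °C; then 6, −78 °C
Reagents that add atoms: none
Why: Iodine–lithium exchange is a polar process that gives the primary alkyllithium without cyclisation onto the allyl group at −78 °C, and its 1,2-addition to the aldehyde forms the C9–C10 bond; the new carbinol centre is left uncontrolled because steps 13 and 14 reset it.

Step 13
Reactants: 18 (1R,7R,8S,11S)-1,11-epoxy alcohol (C10 epimers)
Product: 19 (1R,7R,8S,11R)-1,11-epoxy-10-ketone with 7-OTES and 8-CH2OTBS
Conditions: Dess–Martin periodinane, NaHCO3, CH2Cl2, 23 °C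
Reagents that add atoms: none
Why: Dess–Martin oxidation merges both carbinol epimers into one α,β-epoxy ketone with no enolisable stereocentre next to the carbonyl on the epoxide side.

Step 14
Reactants: 19 (1R,7R,8S,11R)-1,11-epoxy-10-ketone
Product: 20 (1R,7R,8S,10S,11S)-1,11-epoxy-10-ol with 7-OTES and 8-CH2OTBS
Conditions: Zn(BH4)2, Et2O, −20 °C
Reagents that add atoms: none
Why: Chelation-controlled reduction of an α,β-epoxy ketone, in which zinc bridges the carbonyl and epoxide oxygens and hydride enters from the C11-methyl face (the other face is blocked by the cis C2 chain on C1), should give the anti epoxy alcohol and so set C10 as S.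

Step 15
Reactants: 20 (1R,7R,8S,10S,11S)-1,11-epoxy-10-ol
Product: 22 (1R,7R,8S,10S,11R)-triol with 1-CH2OH, 10-OH, 11-OH, 7-OTES and 8-CH2OTBS, via isopropoxysilane 21 (not isolated)
Conditions: (i-PrO)Me2SiCH2MgCl (4 equiv), CuI (20 mol %), THF, −20 → 0 °C; then KF, KHCO3, 30% H2O2, THF/MeOH, 23 °C
Reagents that add atoms: (isopropoxydimethylsilyl)methylmagnesium chloride, CC(C)O[Si](C)(C)C[Mg]Cl; hydrogen peroxide, OO
Why: Copper-catalysed Grignard opening of a 2-methyl-2,3-epoxy alcohol occurs at the non-quaternary carbon (C1) with inversion, assisted by the neighbouring magnesium alkoxide, which sets C1 with its CH2 arm syn to the retained C11 oxygen, and Tamao–Kumada oxidation then gives the CH2OH arm.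

Step 16
Reactants: 22 (1R,7R,8S,10S,11R)-triol
Product: 23 (1R,7R,8S,10S,11R)-diene with 1-CH2OTBS, 10-OTBS, 11-OH, 7-OTES and 8-CH2OTBS
Conditions: TBSOTf (2.3 equiv), 2,6-lutidine, CH2Cl2, −78 → −40 °C
Reagents that add atoms: tert-butyldimethylsilyl trifluoromethanesulfonate, CC(C)(C)[Si](C)(C)OS(=O)(=O)C(F)(F)F
Why: Silyl triflate silylation takes the primary and the secondary hydroxyl, while the tertiary C11 hydroxyl, flanked by two substituted carbons, should not react at low temperature.

Step 17
Reactants: 23 (1R,7R,8S,10S,11R)-diene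
Product: 24 (1R,4E,7R,8S,10S,11R)-cycloundec-4-ene with 1-CH2OTBS, 10-OTBS, 11-OH, 7-OTES and 8-CH2OTBS
Conditions: second-generation Grubbs catalyst RuCl2(=CHPh)(H2IMes)(PCy3) (10 mol %), toluene (1 mM), 80 °C
Reagents that add atoms: none
Why: Ring-closing olefin metathesis, in which the ruthenium alkylidene should load at the unhindered allyl terminus (C5) and close onto the neopentylic vinyl group at high dilution with loss of ethene, is expected to give the trans ring olefin as the less strained geometry next to the gem-dimethyl carbon.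

Step 18
Reactants: 24 (1R,4E,7R,8S,10S,11R)-cycloundec-4-ene, fully silylated
Product: 25 (1R,4E,7R,8S,10S,11R)-1,8-bis(hydroxymethyl)-10-(TBS-oxy)-3,3,7,11-tetramethylcycloundec-4-ene-7,11-diol
Conditions: HF·pyridine, pyridine, THF, 0 → 23 °C
Reagents that add atoms: none
Why: Buffered HF·pyridine desilylation should remove the two primary TBS ethers and the triethylsilyl ether much faster than the secondary TBS ether at C10, which is shielded by the adjacent quaternary carbon.

Step 19
Reactants: 25 (1R,4E,7R,8S,10S,11R)-tetraol mono-TBS ether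
Product: 26 (1S,4E,7R,8R,10S,11R)-1,8-bis(bromomethyl)-10-(TBS-oxy)-3,3,7,11-tetramethylcycloundec-4-ene-7,11-diol
Conditions: CBr4, PPh3, CH2Cl2, 0 °C
Reagents that add atoms: carbon tetrabromide, BrC(Br)(Br)Br
Why: The Appel reaction brominates only the two primary alcohols, the tertiary alcohols being inert, and the silyl ether at C10 prevents tetrahydrofuran formation.

Step 20
Reactants: 26 (1S,4E,7R,8R,10S,11R)-dibromide; 27 bis(pinacolato)diboron
Product: 28 (1S,4E,7R,8R,10S,11R)-10-(TBS-oxy)-3,3,7,11-tetramethyl-1,8-bis[(4,4,5,5-tetramethyl-1,3,2-dioxaborolan-2-yl)methyl]cycloundec-4-ene-7,11-diol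
Conditions: Pd2(dba)3 (5 mol %), t-Bu2MeP·HBF4 (20 mol %), K3PO4, H2O (15 equiv), t-BuOH, 60 °C
Reagents that add atoms: none
Why: Palladium-catalysed Miyaura-type borylation of primary alkyl bromides proceeds through SN2-type oxidative addition of an electron-rich zerovalent palladium phosphine complex, so no free alkyl radical is formed that could cyclise 5-exo onto the C4=C5 olefin, and the tertiary alcohols are tolerated.

**Bromotropone**

Step 21
Reactants: 29 2-methylanisole
Product: 30 1-methoxy-2-methylcyclohexa-1,4-diene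
Conditions: Li, NH3 (l), t-BuOH, THF, −78 → −33 °C
Reagents that add atoms: none
Why: Birch reduction of an anisole protonates ortho and meta to the donors, which leaves methoxy and methyl together on one tetrasubstituted enol ether double bond and an isolated disubstituted olefin.

Step 22
Reactants: 30 1-methoxy-2-methylcyclohexa-1,4-diene
Product: 31 rac-7,7-dibromo-1-methoxy-6-methylbicyclo[4.1.0]hept-3-ene
Conditions: CHBr3, KOt-Bu, pentane, −10 → 0 °C
Reagents that add atoms: bromoform, BrC(Br)Br
Why: Electrophilic dibromocarbene from α-elimination adds by [2+1] cycloaddition far faster to the electron-rich tetrasubstituted enol ether than to the isolated olefin, which puts the future C5' between the methyl- and methoxy-bearing carbons.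

Step 23
Reactants: 31 rac-7,7-dibromo-1-methoxy-6-methylbicyclo[4.1.0]hept-3-ene
Product: 32 rac-7,7-dibromo-1-methoxy-6-methylbicyclo[4.1.0]heptane-3,4-diol (cis-diol)
Conditions: OsO4 (2 mol %), N-methylmorpholine N-oxide, acetone/H2O, 23 °C
Reagents that add atoms: N-methylmorpholine N-oxide, C[N+]1([O-])CCOCC1; water, O
Why: Upjohn syn-dihydroxylation of the remaining olefin should give the cis-diol, whose facial orientation is irrelevant because both carbinol carbons become sp2.

Step 24
Reactants: 32 rac-7,7-dibromo-1-methoxy-6-methylbicyclo[4.1.0]heptane-3,4-diol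
Product: 34 5-bromo-2-hydroxy-6-methoxy-4-methylcyclohepta-2,4,6-trien-1-one, via bicyclic diketone 33 (not isolated)
Conditions: (COCl)2, DMSO, CH2Cl2, −78 °C; Et3N, −78 → 23 °C
Reagents that add atoms: none
Why: Double Swern oxidation gives the 1,2-diketone, whose amine-induced enolisation triggers electrocyclic opening of the gem-dibromocyclopropane with loss of bromide and a proton to the tropolone, one bromine staying on the former carbene carbon C5'.

Step 25
Reactants: 34 5-bromo-2-hydroxy-6-methoxy-4-methylcyclohepta-2,4,6-trien-1-one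
Product: 35 5-bromo-2,6-dimethoxy-4-methylcyclohepta-2,4,6-trien-1-one
Conditions: MeI, K2CO3, acetone, 50 °C
Reagents that add atoms: iodomethane, CI
Why: Williamson O-alkylation of the ambident tropolonate is expected to favour the ether that keeps C1'=O conjugated to the 6'-methoxy group; the regioisomeric ether that should also form would be removed by chromatography.

**Key step and end game**

Step 26
Reactants: 28 (1S,4E,7R,8R,10S,11R)-bis(pinacol boronate); 35 5-bromo-2,6-dimethoxy-4-methylcyclohepta-2,4,6-trien-1-one (2.6 equiv)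
Product: 36 (1R,4E,7R,8R,10S,11R)-10-(TBS-oxy)-3,3,7,11-tetramethylcycloundec-4-ene-7,11-diol in which each CH2 arm (on C1 and C8) is bonded to C5' of a 2,6-dimethoxy-4-methyltropone
Conditions: Pd(OAc)2 (10 mol %), RuPhos (20 mol %), K3PO4 (6 equiv), toluene/H2O (10:1), 85 °C
Reagents that add atoms: none
Why: Zerovalent palladium formed from Pd(OAc)2 and RuPhos inserts into the C5'–Br bond of the electron-poor tropone, the base-activated primary CH2–B carbon (helped by the γ-tertiary hydroxyl, which can form an internal borate) transmetalates, and reductive elimination forms the sp3–sp2 bond, the cycle running once on each arm. The closest known reaction type is the B-alkyl Suzuki–Miyaura coupling of primary alkyl pinacol boronates with hindered aryl bromides under dialkylbiarylphosphine catalysis. No ring is closed and no stereocentre is formed, because the reacting carbons are CH2 groups and the five stereocentres of the carbocycle are spectators. The selectivity needed is oxidative addition at C–Br rather than displacement of either methoxy group, no Heck reaction at the trans ring olefin, and no β-hydride elimination from the alkylpalladium, which the bulky electron-rich phosphine should secure by making reductive elimination fast. Phosphate is too weak a base to ionise the tertiary alcohols appreciably, so the diol should survive uncyclised, and any portion that did cyclise would converge on 37 in step 27.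

Step 27
Reactants: 36 bis(tropone) diol
Product: 37 (1R,4E,7R,8R,10S,11R)-bis(dihydropyrano)tropone: O on C11 bonded to C6' of the tropone on the C1 arm, O on C7 bonded to C6' of the tropone on the C8 arm, each tropone keeping its 2'-OMe, 10-OTBS retained
Conditions: KN(SiMe3)2 (2.2 equiv), THF, −78 → 0 °C
Reagents that add atoms: none
Why: Intramolecular oxa-Michael addition–elimination (vinylogous transesterification) should occur twice, each tertiary alkoxide adding 6-exo-trig to the methoxy-bearing β-carbon C6' of its tropone and expelling methoxide, faster than silyl migration from O10.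

Step 28
Reactants: 37 bis(dihydropyrano)tropone TBS ether
Product: 38 the corresponding C10 alcohol (both 2'-methyl ethers retained)
Conditions: Bu4NF, THF, 23 → 40 °C
Reagents that add atoms: none
Why: Fluoride-induced desilylation removes the hindered secondary TBS ether without affecting the vinylogous ester ethers.

Step 29
Reactants: 38 bis(2'-methoxytropone) alcohol
Product: 39 CNP0283947.4
Conditions: LiOH, THF/H2O, 40 °C; then aq. HCl to pH 4
Reagents that add atoms: lithium hydroxide, [Li+].[OH-]
Why: Alkaline hydrolysis of 2-methoxytropones is an addition–elimination at C2' that expels methoxide and is driven by tropolonate formation, whereas attack at the pyran carbon C6' is unproductive because hydroxide is the better leaving group than the tertiary alkoxide.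

**Compound list**

1 | methyl 3,3-dimethylpent-4-enoate | COC(=O)CC(C)(C)C=C | starting material
2 | 3,3-dimethylpent-4-enal | O=CCC(C)(C)C=C | intermediate
3 | methyl (2Z)-2,5,5-trimethylhepta-2,6-dienoate | C=CC(C)(C)C/C=C(/C)C(=O)OC | intermediate
4 | (2Z)-2,5,5-trimethylhepta-2,6-dien-1-ol | C=CC(C)(C)C/C=C(/C)CO | intermediate
5 | [(2S,3R)-3-(2,2-dimethylbut-3-en-1-yl)-2-methyloxiran-2-yl]methanol | C=CC(C)(C)C[C@H]1O[C@@]1(C)CO | intermediate
6 | (2R,3R)-3-(2,2-dimethylbut-3-en-1-yl)-2-methyloxirane-2-carbaldehyde | C=CC(C)(C)C[C@H]1O[C@@]1(C)C=O | intermediate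
7 | pent-1-en-4-yne | C=CCC#C | starting material
8 | dimethyl[(1E)-2-methylpenta-1,4-dien-1-yl]alumane | C=CC/C(C)=C/[Al](C)C | intermediate
9 | lithium butyl(dimethyl)[(1E)-2-methylpenta-1,4-dien-1-yl]aluminate | [Li+].C=CC/C(C)=C/[Al-](C)(C)CCCC | intermediate
10 | (2E)-3-methylhexa-2,5-dien-1-ol | C=CC/C(C)=C/CO | intermediate
11 | [(2R,3R)-3-methyl-3-(prop-2-en-1-yl)oxiran-2-yl]methanol | OC[C@H]1O[C@]1(C)CC=C | intermediate
12 | tert-butyl(dimethyl){[(2R,3R)-3-methyl-3-(prop-2-en-1-yl)oxiran-2-yl]methoxy}silane | CC(C)(C)[Si](C)(C)OC[C@H]1O[C@]1(C)CC=C | intermediate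
13 | isopropoxysilane: compound 14 with C9H2–SiMe2(Oi-Pr) in place of C9H2–OH, same configuration | CC(C)O[Si](C)(C)C[C@@H](CO[Si](C)(C)C(C)(C)C)[C@](C)(O)CC=C | intermediate
14 | (2S,3R)-2-({[tert-butyl(dimethyl)silyl]oxy}methyl)-3-methylhex-5-ene-1,3-diol | OC[C@@H](CO[Si](C)(C)C(C)(C)C)[C@](C)(O)CC=C | intermediate
15 | (4R,5S)-5-({[tert-butyl(dimethyl)silyl]oxy}methyl)-6-iodo-4-methylhex-1-en-4-ol | IC[C@@H](CO[Si](C)(C)C(C)(C)C)[C@](C)(O)CC=C | intermediate
16 | tert-butyl{[(2S,3R)-2-(iodomethyl)-3-methyl-3-[(triethylsilyl)oxy]hex-5-en-1-yl]oxy}dimethylsilane | IC[C@@H](CO[Si](C)(C)C(C)(C)C)[C@](C)(O[Si](CC)(CC)CC)CC=C | intermediate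
17 | alkyllithium: compound 16 with lithium in place of iodine | [Li]C[C@@H](CO[Si](C)(C)C(C)(C)C)[C@](C)(O[Si](CC)(CC)CC)CC=C | intermediate
18 | (1R,7R,8S,11S)-open-chain 1,11-epoxide, 10-OH (both epimers), 7-OTES, 8-CH2OTBS, vinyl on C3, allyl on C7 | C=CC(C)(C)C[C@H]1O[C@@]1(C)C(O)C[C@@H](CO[Si](C)(C)C(C)(C)C)[C@](C)(O[Si](CC)(CC)CC)CC=C | intermediate
19 | (1R,7R,8S,11R)-open-chain 1,11-epoxy-10-ketone, 7-OTES, 8-CH2OTBS | C=CC(C)(C)C[C@H]1O[C@@]1(C)C(=O)C[C@@H](CO[Si](C)(C)C(C)(C)C)[C@](C)(O[Si](CC)(CC)CC)CC=C | intermediate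
20 | (1R,7R,8S,10S,11S)-open-chain 1,11-epoxy-10-ol, 7-OTES, 8-CH2OTBS | C=CC(C)(C)C[C@H]1O[C@@]1(C)[C@@H](O)C[C@@H](CO[Si](C)(C)C(C)(C)C)[C@](C)(O[Si](CC)(CC)CC)CC=C | intermediate
21 | isopropoxysilane: compound 22 with CH2–SiMe2(Oi-Pr) on C1 in place of CH2OH, same configuration | C=CC(C)(C)C[C@H](C[Si](C)(C)OC(C)C)[C@@](C)(O)[C@@H](O)C[C@@H](CO[Si](C)(C)C(C)(C)C)[C@](C)(O[Si](CC)(CC)CC)CC=C | intermediate
22 | (1R,7R,8S,10S,11R)-open-chain triol: 1-CH2OH, 10-OH, 11-OH, 7-OTES, 8-CH2OTBS | C=CC(C)(C)C[C@H](CO)[C@@](C)(O)[C@@H](O)C[C@@H](CO[Si](C)(C)C(C)(C)C)[C@](C)(O[Si](CC)(CC)CC)CC=C | intermediate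
23 | (1R,7R,8S,10S,11R)-open-chain diene: 1-CH2OTBS, 10-OTBS, 11-OH, 7-OTES, 8-CH2OTBS | C=CC(C)(C)C[C@H](CO[Si](C)(C)C(C)(C)C)[C@@](C)(O)[C@@H](O[Si](C)(C)C(C)(C)C)C[C@@H](CO[Si](C)(C)C(C)(C)C)[C@](C)(O[Si](CC)(CC)CC)CC=C | intermediate
24 | (1R,4E,7R,8S,10S,11R)-cycloundec-4-ene: 1-CH2OTBS, 10-OTBS, 11-OH, 7-OTES, 8-CH2OTBS, 3,3,7,11-tetramethyl | CC1(C)C[C@H](CO[Si](C)(C)C(C)(C)C)[C@@](C)(O)[C@@H](O[Si](C)(C)C(C)(C)C)C[C@@H](CO[Si](C)(C)C(C)(C)C)[C@](C)(O[Si](CC)(CC)CC)C/C=C/1 | intermediate
25 | (1R,4E,7R,8S,10S,11R)-1,8-bis(hydroxymethyl)-10-(TBS-oxy)-3,3,7,11-tetramethylcycloundec-4-ene-7,11-diol | CC1(C)C[C@H](CO)[C@@](C)(O)[C@@H](O[Si](C)(C)C(C)(C)C)C[C@@H](CO)[C@](C)(O)C/C=C/1 | intermediate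
26 | (1S,4E,7R,8R,10S,11R)-1,8-bis(bromomethyl)-10-(TBS-oxy)-3,3,7,11-tetramethylcycloundec-4-ene-7,11-diol | CC1(C)C[C@H](CBr)[C@@](C)(O)[C@@H](O[Si](C)(C)C(C)(C)C)C[C@@H](CBr)[C@](C)(O)C/C=C/1 | intermediate
27 | bis(pinacolato)diboron | CC1(C)OB(OC1(C)C)B1OC(C)(C)C(C)(C)O1 | starting material
28 | (1S,4E,7R,8R,10S,11R)-10-(TBS-oxy)-3,3,7,11-tetramethyl-1,8-bis[(4,4,5,5-tetramethyl-1,3,2-dioxaborolan-2-yl)methyl]cycloundec-4-ene-7,11-diol | CC1(C)OB(C[C@H]2CC(C)(C)/C=C/C[C@@](C)(O)[C@H](CB3OC(C)(C)C(C)(C)O3)C[C@H](O[Si](C)(C)C(C)(C)C)[C@]2(C)O)OC1(C)C | intermediate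
29 | 2-methylanisole | COc1ccccc1C | starting material
30 | 1-methoxy-2-methylcyclohexa-1,4-diene | COC1=C(C)CC=CC1 | intermediate
31 | rac-7,7-dibromo-1-methoxy-6-methylbicyclo[4.1.0]hept-3-ene (cis-fused; one enantiomer drawn) | CO[C@@]12CC=CC[C@]1(C)C2(Br)Br | intermediate
32 | rac-7,7-dibromo-1-methoxy-6-methylbicyclo[4.1.0]heptane-3,4-diol (cis-diol; one enantiomer drawn) | CO[C@@]12C[C@@H](O)[C@@H](O)C[C@]1(C)C2(Br)Br | intermediate
33 | rac-7,7-dibromo-1-methoxy-6-methylbicyclo[4.1.0]heptane-3,4-dione (one enantiomer drawn) | CO[C@@]12CC(=O)C(=O)C[C@]1(C)C2(Br)Br | intermediate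
34 | 5-bromo-2-hydroxy-6-methoxy-4-methylcyclohepta-2,4,6-trien-1-one | Cc1cc(O)c(=O)cc(OC)c1Br | intermediate
35 | 5-bromo-2,6-dimethoxy-4-methylcyclohepta-2,4,6-trien-1-one | Cc1cc(OC)c(=O)cc(OC)c1Br | intermediate
36 | (1R,4E,7R,8R,10S,11R)-bis(tropone) diol: compound 28 with each Bpin replaced by C5' of a 2,6-dimethoxy-4-methyltropone | Cc1cc(OC)c(=O)cc(OC)c1C[C@H]1CC(C)(C)/C=C/C[C@@](C)(O)[C@H](Cc2c(C)cc(OC)c(=O)cc2OC)C[C@H](O[Si](C)(C)C(C)(C)C)[C@]1(C)O | intermediate
37 | (1R,4E,7R,8R,10S,11R)-bis(dihydropyrano)tropone, 2'-OMe on each tropone, 10-OTBS | Cc1cc(OC)c(=O)cc2c1C[C@H]1CC(C)(C)/C=C/C[C@@]3(C)Oc4cc(=O)c(OC)cc(C)c4C[C@@H]3C[C@H](O[Si](C)(C)C(C)(C)C)[C@]1(C)O2 | intermediate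
38 | (1R,4E,7R,8R,10S,11R)-bis(dihydropyrano)tropone, 2'-OMe on each tropone, 10-OH | Cc1cc(OC)c(=O)cc2c1C[C@H]1CC(C)(C)/C=C/C[C@@]3(C)Oc4cc(=O)c(OC)cc(C)c4C[C@@H]3C[C@H](O)[C@]1(C)O2 | intermediate
39 | CNP0283947.4, (1R,4E,7R,8R,10S,11R) in the numbering used here, drawn as the tropolone tautomer of the target SMILES | Cc1cc(=O)c(O)cc2c1C[C@H]1CC(C)(C)/C=C/C[C@@]3(C)Oc4cc(O)c(=O)cc(C)c4C[C@@H]3C[C@H](O)[C@]1(C)O2 | target

**Count and risks**

Total step count: 29. Longest linear sequence: 19 steps (from 7 through steps 6–11, 12–20 and 26–29).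

Steps most likely to fail:

1. Step 26 (double coupling). Transmetalation of the β-branched alkylboronates onto the di-ortho-substituted tropone–palladium intermediate may be slow, so that protodeboronation or stalling after one coupling takes over. Fallback: setting out from 28, treatment with KHF2 in MeOH/H2O would give the dipotassium bis(trifluoroborate) F3, a more nucleophilic and hydrolytically metered boron partner. F3 would be coupled with 35 (Pd(OAc)2, RuPhos, K2CO3, toluene/H2O, 85 °C), rejoining the route at 36.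

2. Step 17 (ring closure). Intermolecular metathesis may compete, and ring closure under kinetic control may deliver the cis ring olefin. Fallback: setting out from 23, the ring would be closed without regard to geometry and the Z-cycloundecene F1 accepted. Epoxidation with mCPBA (NaHCO3, CH2Cl2) would give the cis-epoxide F2. LiPPh2 in THF would open F2 at C5 with inversion, and MeI would quaternise phosphorus. Syn-elimination of the betaine then inverts the olefin and rejoins the route at 24.

3. Step 20 (borylation). Oxidative addition at the β-branched bromides may be sluggish, and β-hydride elimination or oxetane formation from the γ-bromo alcohols may compete. Fallback: setting out from 25, I2, PPh3 and imidazole would give the diiodide F4. F4 would be treated with t-BuLi (6.2 equiv, Et2O, −78 °C; the two alkoxides form first, then two iodine–lithium exchanges) and the dilithio species trapped with 2-isopropoxy-4,4,5,5-tetramethyl-1,3,2-dioxaborolane. This polar lithiation–borylation rejoins the route at 28.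

Further compounds
F1 | step 17 | (1R,4Z,7R,8S,10S,11R)-isomer of cycloundecene 24 | CC1(C)C[C@H](CO[Si](C)(C)C(C)(C)C)[C@@](C)(O)[C@@H](O[Si](C)(C)C(C)(C)C)C[C@@H](CO[Si](C)(C)C(C)(C)C)[C@](C)(O[Si](CC)(CC)CC)C/C=C\1
F2 | step 17 | cis-4,5-epoxide of F1 (either face serves; one drawn) | CC1(C)C[C@H](CO[Si](C)(C)C(C)(C)C)[C@@](C)(O)[C@@H](O[Si](C)(C)C(C)(C)C)C[C@@H](CO[Si](C)(C)C(C)(C)C)[C@](C)(O[Si](CC)(CC)CC)C[C@H]2O[C@@H]12
F3 | step 26 | dipotassium bis(trifluoroborate) corresponding to 28 | [K+].[K+].CC1(C)C[C@H](C[B-](F)(F)F)[C@@](C)(O)[C@@H](O[Si](C)(C)C(C)(C)C)C[C@@H](C[B-](F)(F)F)[C@](C)(O)C/C=C/1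
F4 | step 20 | (1S,4E,7R,8R,10S,11R)-1,8-bis(iodomethyl) analogue of 26 | CC1(C)C[C@H](CI)[C@@](C)(O)[C@@H](O[Si](C)(C)C(C)(C)C)C[C@@H](CI)[C@](C)(O)C/C=C/1
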